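Ring B, the cis-2,3-dimethyl-2,3-dihydropyran-4-one, is disconnected across C2–C3 and O1–C8a. Its C4 carbonyl and C4a=C8a double bond are read as a 1-methoxy-3-silyloxy diene; O1 and C2 come from acetaldehyde. One BINOL–titanium-catalysed aldol–cyclocondensation forms both bonds, closes ring B and sets C2 and C3. The precursor is a dearomatised ring A: C5 ketone, quaternary C6, C7 silyl enol ether, C8 ester arm, C8a methyl enol ether, and the Z triethylsilyl enol ether of the C4a propanoyl group. The O8a methyl and O7 silyl groups are installed while ring A is still aromatic, so only one diene can form.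

Key step: step 12

Remark on numbering: every intermediate is described with the chromane numbering of the target (O1, C2, C3, C4, C4a, C5, C6, C7, C8, C8a). "C10 chain" means (2R)-5-methyl-2-(2-methylprop-1-en-1-yl)hex-5-en-1-yl; "arm" means the (R)-CH(Ph)CH2CO2Me group on C8.

Assumption: the absolute sense of induction of the chiral catalysts in steps 5, 7, 10 and 12 is taken from the accepted models of these catalyst families; if a sense is found reversed, the mirror-image catalyst is used and nothing else changes.

Step 1
Reactants: 1 ethyl 5-oxohexanoate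
Product: 2 ethyl 5-methylhex-5-enoate
Conditions: Ph3PCH3Br, KOtBu, THF, 0 °C to rt
Reagents that add atoms: methyltriphenylphosphonium bromide, C[P+](c1ccccc1)(c1ccccc1)c1ccccc1.[Br-]
Why: Wittig methylenation; the unstabilised ylide adds to the ketone and leaves the ester alone, so the isopropenyl end of the side chain exists before any acidic step.

Step 2
Reactants: 2 ethyl 5-methylhex-5-enoate
Product: 3 5-methylhex-5-enal
Conditions: i-Bu2AlH (1.05 equiv), CH2Cl2, −78 °C; MeOH, aqueous KNaC4H4O6
Reagents that add atoms: none
Why: partial ester reduction; at −78 °C the aluminium hemiacetal survives until the quench and then releases the aldehyde, and the 1,1-disubstituted alkene is inert to the hydride.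

Step 3
Reactants: 4 5-methoxybenzene-1,3-diol; 5 propanenitrile
Product: 6 1-(2,4-dihydroxy-6-methoxyphenyl)propan-1-one
Conditions: ZnCl2, HCl (g), Et2O, 0 °C; then H2O, reflux
Reagents that add atoms: water, O
Why: Houben–Hoesch acylation; the nitrilium ion should attack one of the two equivalent ring carbons between a hydroxyl and the methoxy group, which puts the propanoyl group next to the future O8a methyl ether before any acid-sensitive alkene is present, and the expected minor 2,6-dihydroxy isomer is removed by crystallisation.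

Step 4
Reactants: 6 1-(2,4-dihydroxy-6-methoxyphenyl)propan-1-one; 7 formaldehyde (37% aqueous)
Product: 8 1-[2,4-dihydroxy-6-methoxy-3-(tosylmethyl)phenyl]propan-1-one
Conditions: TolSO2Na, HCO2H/H2O, rt
Reagents that add atoms: sodium p-toluenesulfinate, Cc1ccc(S(=O)[O-])cc1.[Na+]
Why: Mannich-type three-component sulfonylmethylation; substitution should go to the carbon between the two hydroxyls (the future C6), activated by all three oxygens, because the other free carbon is screened by the methoxy methyl group that the neighbouring acyl group turns toward it, and the sulfone is a bench-stable quinone methide precursor.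

Step 5
Reactants: 8 1-[2,4-dihydroxy-6-methoxy-3-(tosylmethyl)phenyl]propan-1-one; 3 5-methylhex-5-enal
Product: 10 1-[(3R)-2,5-dihydroxy-7-methoxy-3-(3-methylbut-3-enyl)chroman-6-yl]propan-1-one (both anomers at C2), via ortho-quinone methide 9 (not isolated)
Conditions: (S)-α,α-diphenylprolinol trimethylsilyl ether (20 mol%), NaHCO3, CH2Cl2/H2O, 0 °C to rt
Reagents that add atoms: none
Why: enamine-catalysed α-alkylation of an aldehyde by an ortho-quinone methide (formal [4+2], then hydrolysis); bicarbonate expels sulfinate from 8, the E enamine of 3 adds to the methide carbon of 9 through its Si face, the one left open by the diphenyl(silyloxy)methyl group of the (S) catalyst, which sets the side-chain center as R, and the aldehyde is held as the lactol of the neighbouring phenol.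

Step 6
Reactants: 10 1-[(3R)-2,5-dihydroxy-7-methoxy-3-(3-methylbut-3-enyl)chroman-6-yl]propan-1-one
Product: 11 1-[3-(C10 chain)-2,4-dihydroxy-6-methoxyphenyl]propan-1-one
Conditions: Ph3PCH(CH3)2I, n-BuLi (3.5 equiv ylide), THF, 0 °C; then 10, −78 °C to rt
Reagents that add atoms: isopropyltriphenylphosphonium iodide, CC(C)[P+](c1ccccc1)(c1ccccc1)c1ccccc1.[I-]
Why: Wittig olefination of a lactol through its open hydroxy aldehyde; excess unstabilised ylide first deprotonates the phenols and then turns the aldehyde into the 2-methylprop-1-enyl group faster than it enolises, so the adjacent R center is kept and the chelated aryl ketone is not touched.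

Step 7
Reactants: 11 1-[3-(C10 chain)-2,4-dihydroxy-6-methoxyphenyl]propan-1-one; 12 (E)-cinnamaldehyde
Product: 13 1-[(4R)-8-(C10 chain)-2,7-dihydroxy-5-methoxy-4-phenylchroman-6-yl]propan-1-one (both anomers at C2)
Conditions: (R)-α,α-diphenylprolinol trimethylsilyl ether (20 mol%), PhCO2H (20 mol%), toluene, rt
Reagents that add atoms: none
Why: iminium-catalysed Friedel–Crafts alkylation with hemiacetal closure, known for electron-rich phenols and enals; the only free ring carbon (the future C8) adds to the β-carbon of the cinnamaldehyde iminium ion on its Re face, the one not covered by the (R) catalyst, which sets the benzylic center as R, and the adjacent hydroxyl (the future O7) traps the aldehyde as the lactol.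

Step 8
Reactants: 13 1-[(4R)-8-(C10 chain)-2,7-dihydroxy-5-methoxy-4-phenylchroman-6-yl]propan-1-one
Product: 14 (4R)-8-(C10 chain)-7-hydroxy-5-methoxy-4-phenyl-6-propanoylchroman-2-one
Conditions: (C5H5NH)[CrO3Cl] (pyridinium chlorochromate), 4 Å molecular sieves, CH2Cl2, 0 °C to rt
Reagents that add atoms: none
Why: chromate oxidation of a lactol to the lactone; the hemiacetal C–H is the only oxidisable carbinol, the chelated phenol and the alkenes should survive the anhydrous conditions, and the lactone now marks O7 as different from O5.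

Step 9
Reactants: 14 (4R)-8-(C10 chain)-7-hydroxy-5-methoxy-4-phenyl-6-propanoylchroman-2-one
Product: 16 methyl (3R)-3-[2-(tert-butyldimethylsilyloxy)-3-(C10 chain)-4-hydroxy-6-methoxy-5-propanoylphenyl]-3-phenylpropanoate, via hydroxy ester 15 (not isolated)
Conditions: NaOMe, MeOH/THF, 0 °C; AcOH; evaporation; then TBSOTf (1.1 equiv), 2,6-lutidine, CH2Cl2, −78 to −20 °C
Reagents that add atoms: sodium methoxide, C[O-].[Na+]; tert-butyldimethylsilyl trifluoromethanesulfonate, CC(C)(C)[Si](C)(C)OS(=O)(=O)C(F)(F)F
Why: methoxide transesterification of the aryl lactone, then selective silylation; ring opening frees O7–H as the only phenol not locked in a hydrogen bond to the propanoyl carbonyl, so one equivalent of silyl triflate should cap O7 and not O5, which fixes the later C7 enol ether by construction and blocks relactonisation.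

Step 10
Reactants: 16 methyl (3R)-3-[2-(tert-butyldimethylsilyloxy)-3-(C10 chain)-4-hydroxy-6-methoxy-5-propanoylphenyl]-3-phenylpropanoate; 17 3-methylbut-2-en-1-yl acetate
Product: 18 ring A dienone: C5 ketone, C6 (S) bearing prenyl and the C10 chain, C7 tert-butyldimethylsilyl enol ether, C8 arm, C8a methyl enol ether, C4a propanoyl
Conditions: Pd2(dba)3·CHCl3 (2.5 mol%), (R,R)-DACH-phenyl Trost ligand (7.5 mol%), Li2CO3, 1,4-dioxane, rt to 40 °C
Reagents that add atoms: none
Why: palladium-catalysed asymmetric allylic dearomatisation (Tsuji–Trost alkylation of a phenoxide at a substituted ortho carbon); the π-prenyl complex formed from zerovalent palladium is attacked at its CH2 end by C6, the only nucleophilic ring carbon that is neither acylated nor blocked by the bulky arm, any O5 prenyl ether re-ionises and funnels to the C-alkylated vinylogous ester, and the ligand pocket should select the face of C6 (its flanks, the O5 oxide and the O7 silyl ether, differ strongly in size) to give the S quaternary center, a minor C6 epimer being a separable diastereomer.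

Step 11
Reactants: 18 ring A dienone with C4a propanoyl
Product: 19 ring A diene: as 18 but with the C4a propanoyl group as its (Z)-1-(triethylsilyloxy)prop-1-enyl ether
Conditions: Et3SiOTf (1.3 equiv), Et3N, CH2Cl2, −78 to −20 °C
Reagents that add atoms: triethylsilyl trifluoromethanesulfonate, CC[Si](CC)(CC)OS(=O)(=O)C(F)(F)F
Why: soft enolisation with silyl triflate and amine; only the propanoyl carbonyl can give a neutral enol silane (C5 has no α-hydrogen and the ester is slower), and allylic strain against ring A puts the methyl group cis to the silyloxy group, giving the Z enol ether that completes the 1-methoxy-3-silyloxy diene with the C4a=C8a methyl enol ether.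

Step 12
Reactants: 19 ring A diene; 20 acetaldehyde
Product: 22 methyl (3R)-3-[(2R,3S,6S)-7-(tert-butyldimethylsilyloxy)-6-(C10 chain)-2,3-dimethyl-6-(3-methylbut-2-enyl)-4,5-dioxo-3,6-dihydro-2H-chromen-8-yl]-3-phenylpropanoate, via methoxy ketal 21 (not isolated)
Conditions: Ti(OiPr)4/(S)-BINOL 1:1 (20 mol%, pre-formed over 4 Å molecular sieves, volatiles removed), 20 (5 equiv), CH2Cl2, −20 °C; then pyridinium p-toluenesulfonate (10 mol%), 0 °C
Reagents that add atoms: none
Why: The BINOL–titanium complex binds acetaldehyde and the Z triethylsilyl enol ether attacks it through C3 (Mukaiyama aldol addition, the stepwise limit of a hetero-Diels–Alder reaction), giving a silyloxocarbenium ion delocalised onto C8a; the titanium aldolate oxygen adds to C8a to give ketal 21, which loses methoxy(triethyl)silane, at the latest on the pyridinium tosylate finish, restoring the C4a=C8a double bond and the C4 ketone. The closest known reaction is the BINOL–Ti(OiPr)4-catalysed aldol–cyclocondensation of 1-methoxy-3-silyloxy dienes with aldehydes to 2,3-dihydropyran-4-ones; here the diene is part of ring A. Ring B closes by a 6-endo-trig addition–elimination of O1 at C8a, the only diene terminus with a leaving group, since C5 is a ketone. C2 is set by the catalyst, (S)-BINOL directing attack on the Si face of the aldehyde as in the allylations and aldol additions of this catalyst, and C3 follows from the syn preference of the Z enol silane in the open or endo transition state, so the two methyl groups should end up cis (2R,3S). The step needs site selectivity between two enol silanes and should get it because C3 is a free CH terminus whereas C8 is fully substituted and carries the bulkier silyl ether; the centers at C6, on the arm and in the side chain are spectators.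

Step 13
Reactants: 22 ring B closed silyl enol ether methyl ester
Product: 24 (3R)-3-[(2R,3S,6S)-6-(C10 chain)-4-hydroxy-2,3-dimethyl-6-(3-methylbut-2-enyl)-5,7-dioxo-3,5,6,7-tetrahydro-2H-chromen-8-yl]-3-phenylpropanoic acid (CNP0155375.4), via methyl ester 23 (not isolated)
Conditions: LiOH·H2O (5 equiv), THF/MeOH/H2O, 0 °C to rt; then 0.5 M aqueous citric acid to pH 3
Reagents that add atoms: lithium hydroxide, [Li+].[OH-]
Why: hydroxide cleaves the C7 silyl enol ether at once (the leaving group is a vinylogous carboxylate) to give the enolate of 23, whose delocalised charge shields C3–H from deprotonation and C8a from attack, and then saponifies the methyl ester; mild acidification gives the acid without touching the alkenes.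

Compound list
1 | ethyl 5-oxohexanoate | CCOC(=O)CCCC(C)=O | starting material
2 | ethyl 5-methylhex-5-enoate | CCOC(=O)CCCC(C)=C | intermediate
3 | 5-methylhex-5-enal | C=C(C)CCCC=O | intermediate
4 | 5-methoxybenzene-1,3-diol | COc1cc(O)cc(O)c1 | starting material
5 | propanenitrile | CCC#N | starting material
6 | 1-(2,4-dihydroxy-6-methoxyphenyl)propan-1-one | CCC(=O)c1c(O)cc(O)cc1OC | intermediate
7 | formaldehyde | C=O | starting material
8 | 1-[2,4-dihydroxy-6-methoxy-3-[(4-methylphenyl)sulfonylmethyl]phenyl]propan-1-one | CCC(=O)c1c(OC)cc(O)c(CS(=O)(=O)c2ccc(C)cc2)c1O | intermediate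
9 | 5-hydroxy-3-methoxy-6-methylidene-4-propanoylcyclohexa-2,4-dien-1-one (ortho-quinone methide, not isolated) | CCC(=O)C1=C(O)C(=C)C(=O)C=C1OC | intermediate
10 | 1-[(3R)-2,5-dihydroxy-7-methoxy-3-(3-methylbut-3-enyl)-3,4-dihydro-2H-chromen-6-yl]propan-1-one, both anomers at C2 | CCC(=O)c1c(OC)cc2OC(O)[C@H](CCC(C)=C)Cc2c1O | intermediate
11 | 1-[2,4-dihydroxy-6-methoxy-3-[(2R)-5-methyl-2-(2-methylprop-1-enyl)hex-5-enyl]phenyl]propan-1-one | CCC(=O)c1c(OC)cc(O)c(C[C@H](C=C(C)C)CCC(C)=C)c1O | intermediate
12 | (E)-cinnamaldehyde | O=C/C=C/c1ccccc1 | starting material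
13 | 1-[(4R)-2,7-dihydroxy-5-methoxy-8-[(2R)-5-methyl-2-(2-methylprop-1-enyl)hex-5-enyl]-4-phenyl-3,4-dihydro-2H-chromen-6-yl]propan-1-one, both anomers at C2 | CCC(=O)c1c(O)c(C[C@H](C=C(C)C)CCC(C)=C)c2OC(O)C[C@H](c3ccccc3)c2c1OC | intermediate
14 | (4R)-7-hydroxy-5-methoxy-8-[(2R)-5-methyl-2-(2-methylprop-1-enyl)hex-5-enyl]-4-phenyl-6-propanoyl-3,4-dihydrochromen-2-one | CCC(=O)c1c(O)c(C[C@H](C=C(C)C)CCC(C)=C)c2OC(=O)C[C@H](c3ccccc3)c2c1OC | intermediate
15 | methyl (3R)-3-[2,4-dihydroxy-6-methoxy-3-[(2R)-5-methyl-2-(2-methylprop-1-enyl)hex-5-enyl]-5-propanoylphenyl]-3-phenylpropanoate (not isolated) | CCC(=O)c1c(O)c(C[C@H](C=C(C)C)CCC(C)=C)c(O)c([C@H](CC(=O)OC)c2ccccc2)c1OC | intermediate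
16 | methyl (3R)-3-[2-[tert-butyl(dimethyl)silyl]oxy-4-hydroxy-6-methoxy-3-[(2R)-5-methyl-2-(2-methylprop-1-enyl)hex-5-enyl]-5-propanoylphenyl]-3-phenylpropanoate | CCC(=O)c1c(O)c(C[C@H](C=C(C)C)CCC(C)=C)c(O[Si](C)(C)C(C)(C)C)c([C@H](CC(=O)OC)c2ccccc2)c1OC | intermediate
17 | 3-methylbut-2-en-1-yl acetate (prenyl acetate) | CC(=O)OCC=C(C)C | starting material
18 | methyl (3R)-3-[(3S)-2-[tert-butyl(dimethyl)silyl]oxy-6-methoxy-3-(3-methylbut-2-enyl)-3-[(2R)-5-methyl-2-(2-methylprop-1-enyl)hex-5-enyl]-4-oxo-5-propanoylcyclohexa-1,5-dien-1-yl]-3-phenylpropanoate (ring position 3 = C6) | C=C(C)CC[C@@H](C=C(C)C)C[C@@]1(CC=C(C)C)C(=O)C(C(=O)CC)=C(OC)C([C@H](CC(=O)OC)c2ccccc2)=C1O[Si](C)(C)C(C)(C)C | intermediate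
19 | methyl (3R)-3-[(3S)-2-[tert-butyl(dimethyl)silyl]oxy-6-methoxy-3-(3-methylbut-2-enyl)-3-[(2R)-5-methyl-2-(2-methylprop-1-enyl)hex-5-enyl]-4-oxo-5-[(Z)-1-(triethylsilyloxy)prop-1-enyl]cyclohexa-1,5-dien-1-yl]-3-phenylpropanoate (precursor of the key step) | C=C(C)CC[C@@H](C=C(C)C)C[C@@]1(CC=C(C)C)C(=O)C(/C(O[Si](CC)(CC)CC)=C/C)=C(OC)C([C@H](CC(=O)OC)c2ccccc2)=C1O[Si](C)(C)C(C)(C)C | intermediate
20 | acetaldehyde | CC=O | starting material
21 | ring B ketal: as 22, but C8a is sp3 and carries OMe and O1, and C4 is the triethylsilyl enol ether of a C4=C4a double bond; (2R,3S,6S), mixture at C8a (not isolated) | C=C(C)CC[C@@H](C=C(C)C)C[C@@]1(CC=C(C)C)C(=O)C2=C(O[Si](CC)(CC)CC)[C@@H](C)[C@@H](C)OC2(OC)C([C@H](CC(=O)OC)c3ccccc3)=C1O[Si](C)(C)C(C)(C)C | intermediate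
22 | methyl (3R)-3-[(2R,3S,6S)-7-[tert-butyl(dimethyl)silyl]oxy-2,3-dimethyl-6-(3-methylbut-2-enyl)-6-[(2R)-5-methyl-2-(2-methylprop-1-enyl)hex-5-enyl]-4,5-dioxo-3,6-dihydro-2H-chromen-8-yl]-3-phenylpropanoate (product of the key step) | C=C(C)CC[C@@H](C=C(C)C)C[C@@]1(CC=C(C)C)C(=O)C2=C(O[C@H](C)[C@H](C)C2=O)C([C@H](CC(=O)OC)c2ccccc2)=C1O[Si](C)(C)C(C)(C)C | intermediate
23 | methyl (3R)-3-[(2R,3S,6S)-4-hydroxy-2,3-dimethyl-6-(3-methylbut-2-enyl)-6-[(2R)-5-methyl-2-(2-methylprop-1-enyl)hex-5-enyl]-5,7-dioxo-3,5,6,7-tetrahydro-2H-chromen-8-yl]-3-phenylpropanoate (not isolated) | C=C(C)CC[C@@H](C=C(C)C)C[C@@]1(CC=C(C)C)C(=O)C2=C(O)[C@@H](C)[C@@H](C)OC2=C([C@H](CC(=O)OC)c2ccccc2)C1=O | intermediate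
24 | (3R)-3-[(2R,3S,6S)-4-hydroxy-2,3-dimethyl-6-(3-methylbut-2-enyl)-6-[(2R)-5-methyl-2-(2-methylprop-1-enyl)hex-5-enyl]-5,7-dioxo-3,5,6,7-tetrahydro-2H-chromen-8-yl]-3-phenylpropanoic acid | C=C(C)CC[C@@H](C=C(C)C)C[C@@]1(CC=C(C)C)C(=O)C2=C(O)[C@@H](C)[C@@H](C)OC2=C([C@H](CC(=O)O)c2ccccc2)C1=O | target

Total step count: 13. Longest linear sequence: 11 steps (steps 3 to 13 from 4; equally steps 1, 2 and 5 to 13 from 1).

Steps most likely to fail

1. Step 12. The enol silane is cross-conjugated with a vinylogous ester and may be too weak a nucleophile for the mild titanium catalyst; acetaldehyde may oligomerise; or the syn preference may erode and give the trans-dimethyl ring. The fallback replaces catalysis by a reagent-controlled boron aldol and sets out from ketone 18. Diisopinocampheylboron triflate (the enantiomer that attacks the Si face of the aldehyde) and i-Pr2NEt give the Z boron enolate of the propanoyl group. Addition of 20 at −78 °C and a non-oxidative work-up give the syn β-hydroxy ketone F1. Catalytic camphorsulfonic acid in CH2Cl2 then adds the new hydroxyl to C8a with loss of methanol, closing ring B and coming back to the route at 22.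

2. Step 10. The catalyst may fail to distinguish the two faces of C6, or O-prenylation may not turn over to the crowded carbon. The fallback transfers chirality through a sigmatropic shift and sets out from phenol 16. Mitsunobu etherification of O5–H with (S)-but-3-en-2-ol (PPh3, DIAD, inversion) gives the (R)-but-3-en-2-yl ether F2. Aromatic Claisen rearrangement (toluene, 110 °C, or Eu(fod)3) through the chair transition state with an equatorial methyl group delivers an (E)-but-2-enyl group to the required face of C6, the only ortho carbon of O5 without an acyl group, giving the but-2-enyl dienone F3. Cross metathesis with 2-methyl-2-butene (second-generation Grubbs catalyst) converts the but-2-enyl into the prenyl group and comes back to the route at 18.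

3. Step 5. The quinone methide may condense with free ring positions of 8 or 10 or alkylate the amine catalyst, and the enantioselectivity may be low. The fallback uses a stoichiometric auxiliary and sets out from aldehyde 3 and sulfone 8. Condensation of 3 with (R)-1-amino-2-(methoxymethyl)pyrrolidine gives the RAMP hydrazone F4. Deprotonation with LiN(i-Pr)2 (excess, THF, −78 °C) and addition of 8, from which the excess base releases the quinone methide, gives the alkylated hydrazone F5 with the R side-chain center under auxiliary control. Hydrolysis with aqueous oxalic acid frees the aldehyde, which closes to lactol 10, where the route resumes.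

Further compounds
F1 | step 12 | syn aldol: as 18 but with the C4a propanoyl group extended to (2S,3R)-3-hydroxy-2-methylbutanoyl (C3 S, C2 R in chromane numbering) | C=C(C)CC[C@@H](C=C(C)C)C[C@@]1(CC=C(C)C)C(=O)C(C(=O)[C@@H](C)[C@@H](C)O)=C(OC)C([C@H](CC(=O)OC)c2ccccc2)=C1O[Si](C)(C)C(C)(C)C
F2 | step 10 | methyl (3R)-3-[4-[(2R)-but-3-en-2-yl]oxy-2-[tert-butyl(dimethyl)silyl]oxy-6-methoxy-3-[(2R)-5-methyl-2-(2-methylprop-1-enyl)hex-5-enyl]-5-propanoylphenyl]-3-phenylpropanoate | CCC(=O)c1c(O[C@H](C)C=C)c(C[C@H](C=C(C)C)CCC(C)=C)c(O[Si](C)(C)C(C)(C)C)c([C@H](CC(=O)OC)c2ccccc2)c1OC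
F3 | step 10 | ring A dienone as 18 with an (E)-but-2-enyl group in the place of the prenyl group on C6, same spatial arrangement at C6 | C=C(C)CC[C@@H](C=C(C)C)C[C@@]1(C/C=C/C)C(=O)C(C(=O)CC)=C(OC)C([C@H](CC(=O)OC)c2ccccc2)=C1O[Si](C)(C)C(C)(C)C
F4 | step 5 | (E)-N-[(2R)-2-(methoxymethyl)pyrrolidin-1-yl]-5-methylhex-5-en-1-imine (RAMP hydrazone of 3) | C=C(C)CCC/C=N/N1CCC[C@@H]1COC
F5 | step 5 | RAMP hydrazone of (2R)-2-[(2,6-dihydroxy-4-methoxy-3-propanoylphenyl)methyl]-5-methylhex-5-enal | CCC(=O)c1c(OC)cc(O)c(C[C@H](/C=N/N2CCC[C@@H]2COC)CCC(C)=C)c1O
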